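**Retrosynthetic overview**
1. The central cyclobutane is opened in two polarity-inverted stages, not as a cycloaddition. C8–C8' is cut first (oxidative union of the two nucleophilic γ-carbons of a bis-furanolate). C9–C9' is cut second and is the key bond: a reductive union of two normally electrophilic δ-carbons through the SmI2-derived C9 radical/anion of an aromatic samarium furanolate. This leads to 2 × chloranthalactone A.
2. Butenolide: chloranthalactone A ⇒ tricyclic C12 ketone + ethyl pyruvate (C7 aldol, dehydration, enol lactonisation).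
3. Cyclopropane and ring A together: tricyclic ketone ⇒ 2-substituted acrolein tosylhydrazone (intramolecular vinyl-carbene cyclopropanation of the C10 vinyl group).
4. Ring B with the C5/C10 pair: enal ⇒ 3-methyl-3-vinyl-4-isopropenylcyclohexanone ⇒ (+)-verbenone + vinyl Grignard reagent (conjugate addition, cyclobutane fragmentation).
5. Order of ring formation: ring B (from verbenone) → cyclopropane + ring A → butenolide → central cyclobutane.

Assumptions: lindenane numbering (C1–C15, primes for the second half) is used throughout, and (1R,5R)-(+)-verbenone is bought enantiopure.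

**Step 1**
Reactants: 1 (1R,5R)-(+)-verbenone; 2 vinylmagnesium bromide
Product: 4 (1R,4S,5S)-4-ethenyl-4,6,6-trimethylbicyclo[3.1.1]heptan-2-one (vinyl anti to the CMe2 bridge), via bromomagnesium enolate 3 (not isolated)
Conditions: 2 (1.5 equiv), CuI (0.2 equiv), THF, −40 → 0 °C; then H2O
Reagents that add atoms: vinylmagnesium bromide (2), C=C[Mg]Br
Why: Copper-catalysed conjugate addition, in which the gem-dimethyl bridge blocks one enone face, so vinyl enters anti to it and sets quaternary C10 with its methyl trans to H-5.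

**Step 2**
Reactants: 4 vinyl adduct
Product: 6 (3S,4S)-3-ethenyl-3-methyl-4-(prop-1-en-2-yl)cyclohexan-1-one, via enol acetate 5 (not isolated)
Conditions: Zn(OAc)2, BF3·OEt2, Ac2O, CH2Cl2, 0 °C → rt; then K2CO3 (cat.), MeOH, rt
Reagents that add atoms: none
Why: Lewis-acid-promoted acetylative fragmentation of the strained cyclobutyl ketone gives a tertiary cation that loses a methyl proton, and methanolysis of 5 frees the ketone, while C5 and C10 are untouched so vinyl and isopropenyl end up trans-diequatorial.

**Step 3**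
Reactants: 6 cyclohexanone
Product: 8 2-[(1R,2S)-2-ethenyl-2-methyl-4-oxocyclohexyl]prop-2-enal, via allylic alcohol 7 (not isolated)
Conditions: SeO2 (0.3 equiv), t-BuOOH (2.5 equiv), CH2Cl2, 0 °C → rt; filter; MnO2 (15 equiv), CH2Cl2, rt
Reagents that add atoms: tert-butyl hydroperoxide, CC(C)(C)OO (oxygen atom, relayed through SeO2, O=[Se]=O)
Why: Riley-type allylic oxidation (ene reaction, then [2,3]-shift) hits only the methyl of the 1,1-disubstituted alkene because the vinyl group has no allylic hydrogen, MnO2 converges 7 to the enal, and no stereocentre is touched.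

**Step 4**
Reactants: 8 enal
Product: 11 (1R,3S,5S,10S)-11,12,13-trinorlinden-4(15)-en-8-one (3/5/6 tricycle; C10 methyl β; H-5 α; cyclopropane CH2 β; C4 exocyclic methylene), via tosylhydrazone 9 (not isolated), via vinyl diazoalkane 10 (not isolated)
Conditions: TsNHNH2 (1.0 equiv), 4 Å MS, THF, 0 °C → rt; then LiOt-Bu (1.1 equiv), Pd2(dba)3 (2.5 mol %), 60 °C
Reagents that add atoms: none
Why: Bamford–Stevens release of 10 and palladium-catalysed intramolecular cyclopropanation through an allylic (vinyl) carbene is a known reaction type for 2-substituted acrolein tosylhydrazones, and on the trans-diequatorial chair only the vinyl rotamer with its CH2 terminus syn to the axial C10 methyl reaches the carbene, which sets C1 (R) and C3 (S), closes a trans-fused ring A, and relies on the hindered β-quaternary ring ketone condensing with TsNHNH2 more slowly than the aldehyde.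

**Step 5**
Reactants: 11 tricyclic ketone; 12 ethyl pyruvate
Product: 14 ethyl 2-hydroxy-2-[(1R,3S,5S,10S)-8-oxo-11,12,13-trinorlinden-4(15)-en-7-yl]propanoate (mixture at C7 and C11), via lithium enolate 13 (not isolated)
Conditions: LiN(i-Pr)2 (1.05 equiv), THF, −78 °C; 12 (1.3 equiv), −78 °C; AcOH quench at −78 °C
Reagents that add atoms: ethyl pyruvate (12), CCOC(=O)C(C)=O
Why: Kinetic deprotonation occurs at C7 because C9 is neopentyl, the enolate adds to the ketone carbonyl of pyruvate (directed aldol addition), and the new C7 and C11 centres form as a mixture that step 6 erases.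

**Step 6**
Reactants: 14 aldol adduct
Product: 17 chloranthalactone A [(1R,3S,5S,10S)-lindena-4(15),7(11),8-trien-12,8-olide], via tertiary mesylate 15 (not isolated), via enone ester 16 (not isolated)
Conditions: MsCl (2 equiv), Et3N (5 equiv), CH2Cl2, 0 °C → rt; then DBU (0.5 equiv), 40 °C
Reagents that add atoms: none
Why: Mesylation and E1cB elimination give tetrasubstituted enone ester 16, whose E and Z forms interconvert through the dienolate, and the C9 enolate oxygen of the Z form is acylated intramolecularly (enol lactonisation) with loss of ethanol, while base-only conditions spare the acid-sensitive vinylcyclopropane and no stereocentre is affected.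

**Step 7 (key step)**
Reactants: 17 chloranthalactone A (2 molecules)
Product: 20 target CNP0265879.1 (C2-symmetric 8,8':9,9' head-to-head cyclodimer of 17; 1R,3S,5S,8R,9S,10S in each half), via samarium furanolate C9 radical 18 (not isolated), via bis(samarium furanolate) 19 (not isolated)
Conditions: SmI2 (0.1 M in THF, 1.05 equiv per 17) added over 30 min to 17 (0.2 M) and HMPA (4 equiv), THF, −78 °C; then I2 (0.55 equiv per 17), −78 → 0 °C
Reagents that add atoms: none
Why: Proposed new method: one electron from SmI2–HMPA converts the alkylidene butenolide, whose C9 is normally the electrophilic δ-terminus of a 1,6-acceptor, into the aromatic trivalent samarium 2-furanolate 18 with furfuryl-type radical (after a second electron, carbanion) character at C9, so C9 bonds to C9' of a second molecule on the α face anti to the axial C10 methyl of both homochiral partners and sets C9 and C9' (S,S) in the C2-symmetric sense; iodine then removes two electrons from 19, whose nucleophilic γ-carbons C8 and C8' can only meet on the face already tied by C9–C9' (cis fusion on both sides, lactone oxygens trans, C8 and C8' R), α-coupling being excluded by a bridgehead alkene; the closest known reaction types are SmI2–HMPA reductive β,β-dimerisation of unsaturated esters, cathodic hydrodimerisation, radical-anion [2+2] cycloaddition of enones, and I2- or CuCl2-mediated closure of 1,4-bis-enolates to cyclobutanes.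

**Compound list**
1 | (1R,5R)-(+)-verbenone, (1R,5R)-4,6,6-trimethylbicyclo[3.1.1]hept-3-en-2-one | CC1=CC(=O)[C@@H]2C[C@H]1C2(C)C | starting material
2 | vinylmagnesium bromide | C=C[Mg]Br | starting material
3 | bromomagnesium enolate of 4 | C=C[C@]1(C)C=C(O[Mg]Br)[C@@H]2C[C@H]1C2(C)C | intermediate
4 | (1R,4S,5S)-4-ethenyl-4,6,6-trimethylbicyclo[3.1.1]heptan-2-one | C=C[C@]1(C)CC(=O)[C@@H]2C[C@H]1C2(C)C | intermediate
5 | (4S,5S)-5-ethenyl-5-methyl-4-(prop-1-en-2-yl)cyclohex-1-en-1-yl acetate | C=C[C@]1(C)CC(OC(C)=O)=CC[C@H]1C(C)=C | intermediate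
6 | (3S,4S)-3-ethenyl-3-methyl-4-(prop-1-en-2-yl)cyclohexan-1-one | C=C[C@]1(C)CC(=O)CC[C@H]1C(C)=C | intermediate
7 | (3S,4R)-3-ethenyl-4-(3-hydroxyprop-1-en-2-yl)-3-methylcyclohexan-1-one | C=C[C@]1(C)CC(=O)CC[C@H]1C(=C)CO | intermediate
8 | 2-[(1R,2S)-2-ethenyl-2-methyl-4-oxocyclohexyl]prop-2-enal | C=C[C@]1(C)CC(=O)CC[C@H]1C(=C)C=O | intermediate
9 | N'-[(E)-2-[(1R,2S)-2-ethenyl-2-methyl-4-oxocyclohexyl]prop-2-enylidene]-4-methylbenzenesulfonohydrazide | C=C[C@]1(C)CC(=O)CC[C@H]1C(=C)/C=N/NS(=O)(=O)c1ccc(C)cc1 | intermediate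
10 | (3S,4R)-4-(3-diazoprop-1-en-2-yl)-3-ethenyl-3-methylcyclohexan-1-one | C=C[C@]1(C)CC(=O)CC[C@H]1C(=C)C=[N+]=[N-] | intermediate
11 | (1R,3S,5S,10S)-11,12,13-trinorlinden-4(15)-en-8-one | C=C1[C@H]2C[C@H]2[C@@]2(C)[C@H]1CCC(=O)C2 | intermediate
12 | ethyl pyruvate | CCOC(=O)C(C)=O | starting material
13 | lithium C7–C8 enolate of 11 | C=C1[C@H]2C[C@H]2[C@@]2(C)[C@H]1CC=C(O[Li])C2 | intermediate
14 | ethyl 2-hydroxy-2-[(1R,3S,5S,10S)-8-oxo-11,12,13-trinorlinden-4(15)-en-7-yl]propanoate, mixture at C7 and C11 | C=C1[C@H]2C[C@H]2[C@@]2(C)[C@H]1CC(C(C)(O)C(=O)OCC)C(=O)C2 | intermediate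
15 | C11 methanesulfonate of 14 | C=C1[C@H]2C[C@H]2[C@@]2(C)[C@H]1CC(C(C)(OS(C)(=O)=O)C(=O)OCC)C(=O)C2 | intermediate
16 | ethyl 2-[(1R,3S,5S,10S)-8-oxo-11,12,13-trinorlinden-4(15)-en-7-ylidene]propanoate, E/Z mixture | C=C1[C@H]2C[C@H]2[C@@]2(C)[C@H]1CC(=C(C)C(=O)OCC)C(=O)C2 | intermediate
17 | chloranthalactone A, (1R,3S,5S,10S)-lindena-4(15),7(11),8-trien-12,8-olide | C=C1[C@H]2C[C@H]2[C@@]2(C)[C@H]1CC1=C(C)C(=O)OC1=C2 | intermediate
18 | diiodosamarium 2-furanolate of 17 with the radical centre at C9 (trivalent samarium) | C=C1[C@H]2C[C@H]2[C@@]2(C)[C@H]1CC1=C(OC(O[Sm](I)I)=C1C)[CH]2 | intermediate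
19 | (9S,9'S)-9,9'-linked bis(diiodosamarium 2-furanolate), new bond α on both halves | C=C1[C@H]2C[C@H]2[C@@]2(C)[C@H]1CC1=C(OC(O[Sm](I)I)=C1C)[C@H]2[C@@H]1C2=C(C[C@H]3C(=C)[C@H]4C[C@H]4[C@]13C)C(C)=C(O[Sm](I)I)O2 | intermediate
20 | CNP0265879.1, C2-symmetric 8,8':9,9' cyclodimer of 17 (1R,3S,5S,8R,9S,10S in each half) | C=C1[C@H]2C[C@H]2[C@@]2(C)[C@H]1CC1=C(C)C(=O)O[C@]13[C@H]2[C@H]1[C@@]2(C)[C@@H]4C[C@@H]4C(=C)[C@@H]2CC2=C(C)C(=O)O[C@@]213 | target

**Total step count:** 7. **Longest linear sequence:** 7 (steps 1–7; step 7 consumes two molecules of 17).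

**Three steps most likely to fail**

Step 7. Oxidation of 19 may break the C9–C9' bond in a Grob-type fragmentation and simply return 17, which can be recycled. Alternatively, 18 may be over-reduced and protonated on work-up. The fallback leaves electron-transfer chemistry and closes both bonds in one photochemical event. Compound 17 is irradiated (medium-pressure Hg lamp, Pyrex, degassed hexane, rt), so that excited alkylidene butenolide adds head-to-head to a ground-state molecule across the two α faces. It sets out from 17, comes back at 20 and makes no new compound (F0).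

Step 4. The ring ketone of 8 may compete for TsNHNH2, and 10 may close to a pyrazole before palladium captures it. The fallback changes the protecting-group logic so that only one carbonyl group is ever present. It sets out from 6. The ketone is masked (ethylene glycol, PPTS, benzene, Dean–Stark) as (7S,8S)-7-ethenyl-7-methyl-8-(prop-1-en-2-yl)-1,4-dioxaspiro[4.5]decane F1. Oxidation as in step 3 gives 2-[(7S,8R)-7-ethenyl-7-methyl-1,4-dioxaspiro[4.5]decan-8-yl]prop-2-enal F2. Condensation with TsNHNH2 gives the isolated, dried (E)-tosylhydrazone ketal F3. Its sodium salt (NaH, THF) is added slowly to Pd2(dba)3 in THF at 60 °C to give the ethylene ketal of the tricyclic ketone F4. PPTS in wet acetone then releases the ketone, and the route is rejoined at 11.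

Step 3. SeO2 may stall at 7, over-oxidise, or attack the α-positions of the ketone. The fallback replaces oxygen transfer by halogen transfer and sets out from 6. Ene-type chlorination with HOCl made from Ca(OCl)2 and CO2 (CH2Cl2–H2O, 0 °C) is selective for the 1,1-disubstituted alkene. It gives (3S,4R)-4-(3-chloroprop-1-en-2-yl)-3-ethenyl-3-methylcyclohexan-1-one F5. Kornblum oxidation (DMSO, NaHCO3, NaI cat., 80 °C) then gives the enal, and the route is rejoined at 8.

**Further compounds**
F0 | step 7 | none | none
F1 | step 4 | (7S,8S)-7-ethenyl-7-methyl-8-(prop-1-en-2-yl)-1,4-dioxaspiro[4.5]decane | C=C[C@]1(C)CC2(CC[C@H]1C(C)=C)OCCO2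
F2 | step 4 | 2-[(7S,8R)-7-ethenyl-7-methyl-1,4-dioxaspiro[4.5]decan-8-yl]prop-2-enal | C=C[C@]1(C)CC2(CC[C@H]1C(=C)C=O)OCCO2
F3 | step 4 | (E)-tosylhydrazone ketal, N'-[(E)-2-[(7S,8R)-7-ethenyl-7-methyl-1,4-dioxaspiro[4.5]decan-8-yl]prop-2-enylidene]-4-methylbenzenesulfonohydrazide | C=C[C@]1(C)CC2(CC[C@H]1C(=C)/C=N/NS(=O)(=O)c1ccc(C)cc1)OCCO2
F4 | step 4 | ethylene ketal of the tricyclic ketone, (1R,3S,5S,10S)-8,8-ethylenedioxy-11,12,13-trinorlinden-4(15)-ene | C=C1[C@H]2C[C@H]2[C@@]2(C)[C@H]1CCC1(C2)OCCO1
F5 | step 3 | (3S,4R)-4-(3-chloroprop-1-en-2-yl)-3-ethenyl-3-methylcyclohexan-1-one | C=C[C@]1(C)CC(=O)CC[C@H]1C(=C)CCl
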